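The route rests on opening the 2-pyrone ring at C3–C4 and O1–C2. The key step exploits that pyrone C2–C3 is an acetate unit carrying the ethylene tether, whereas C4 (with its methyl), C5, C6 (with the 3-furyl ring) and O1 are the carbon–oxygen chain of 1-(furan-3-yl)but-2-yn-1-one. In one operation a malonic acid half thioester should add decarboxylatively to the ynone and lactonize to the aromatic pyrone. Its precursor carries, on a two-carbon tether, the trans-fused (3aR,7aR) hydroxy keto lactone, made by a carbene-catalysed desymmetrizing benzoin cyclization and ozonolytic opening of the resulting acyloin ring; the enone is added last.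

Key step: step 14

Assumption: the target SMILES is read as the trans-fused lactone (C3a tether anti to the C7a hydroxyl), and the antipode of the chiral triazolium catalyst in step 5 is taken to be the one that gives (3aR,7aR)-8, since both antipodes are accessible.

Numbering: 2-benzofuran numbering is used for the lactone bicycle (C1 lactone carbonyl, C3 OCH2, C3a, C4 ketone, C7a carbinol). Indene numbering of 8–11 coincides with it at C1, C3a, C4–C7 and C7a. TBS = tert-butyldimethylsilyl, TMS = trimethylsilyl.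

Step 1
Reactants: 1 2-(prop-2-en-1-yl)cyclohexane-1,3-dione; 2 formaldehyde
Product: 3 2-(hydroxymethyl)-2-(prop-2-en-1-yl)cyclohexane-1,3-dione
Conditions: 37% aq. HCHO, Et3N (cat.), THF, 0 °C → rt
Reagents that add atoms: none
Why: Aldol hydroxymethylation of the acidic C2–H of the 2-substituted 1,3-dione should give the quaternary carbinol, which is still achiral, so no stereocenter arises.

Step 2
Reactants: 3 2-(hydroxymethyl)-2-(prop-2-en-1-yl)cyclohexane-1,3-dione
Product: 4 2-[(TBS-oxy)methyl]-2-(prop-2-en-1-yl)cyclohexane-1,3-dione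
Conditions: TBSCl, imidazole, DMF, 0 °C → rt
Reagents that add atoms: tert-butyl(chloro)dimethylsilane, CC(C)(C)[Si](C)(C)Cl
Why: Imidazole-promoted silylation of the primary alcohol should block retro-aldol loss of formaldehyde in the later basic steps.

Step 3
Reactants: 4 2-[(TBS-oxy)methyl]-2-(prop-2-en-1-yl)cyclohexane-1,3-dione
Product: 6 2-[(TBS-oxy)methyl]-2-(3-hydroxypropyl)cyclohexane-1,3-dione, via catechol boronate 5 (not isolated)
Conditions: catecholborane, RhCl(PPh3)3 (2 mol %), THF, rt; then H2O2, NaH2PO4/Na2HPO4 buffer (pH 7), 0 °C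
Reagents that add atoms: hydrogen peroxide, OO
Why: Rhodium-catalysed hydroboration should put boron on the terminal alkene carbon in preference to ketone reduction, and buffered peroxide oxidation (anti-Markovnikov hydration overall) avoids retro-Claisen opening of the dione.

Step 4
Reactants: 6 2-[(TBS-oxy)methyl]-2-(3-hydroxypropyl)cyclohexane-1,3-dione
Product: 7 3-{1-[(TBS-oxy)methyl]-2,6-dioxocyclohexyl}propanal
Conditions: Dess–Martin periodinane, CH2Cl2, rt
Reagents that add atoms: none
Why: Dess–Martin oxidation should take the primary alcohol to the aldehyde under neutral conditions that leave the silyl ether and the dione intact.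

Step 5
Reactants: 7 3-{1-[(TBS-oxy)methyl]-2,6-dioxocyclohexyl}propanal
Product: 8 (3aR,7aR)-3a-[(TBS-oxy)methyl]-7a-hydroxyhexahydro-1H-indene-1,4(2H)-dione (cis-fused; 7a-OH cis to the 3a-CH2OTBS group)
Conditions: chiral aminoindanol-derived N-pentafluorophenyl triazolium tetrafluoroborate (10 mol %), Et3N (10 mol %), toluene, rt
Reagents that add atoms: none
Why: In this intramolecular crossed benzoin reaction the carbene turns the aldehyde into an acyl-anion equivalent that adds to one of the two enantiotopic ring carbonyls (desymmetrization under catalyst control, fixing C3a and C7a as R,R), and because the tether reaches a carbonyl only from its own face the new cyclopentanone is cis-fused, which places the C7a hydroxyl cis to the silyloxymethyl group and the acyl carbon cis to the chain.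

Step 6
Reactants: 8 (3aR,7aR)-3a-[(TBS-oxy)methyl]-7a-hydroxyhexahydro-1H-indene-1,4(2H)-dione
Product: 10 (3aR,7aR)-3a-[(TBS-oxy)methyl]-7a-(TMS-oxy)hexahydrospiro[indene-4,2'-[1,3]dioxolan]-1(2H)-one (C4 ethylene ketal), via tertiary silyl ether 9 (not isolated)
Conditions: N,O-bis(trimethylsilyl)acetamide, CH2Cl2, rt; then Me3SiOCH2CH2OSiMe3, TMSOTf (5 mol %), −78 → −20 °C; pyridine
Reagents that add atoms: N,O-bis(trimethylsilyl)acetamide, CC(=N[Si](C)(C)C)O[Si](C)(C)C; 1,2-bis(trimethylsilyloxy)ethane, C[Si](C)(C)OCCO[Si](C)(C)C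
Why: Silyl-triflate-catalysed ketalization should be selective for the cyclohexanone carbonyl C4, because the cyclopentanone carbonyl C1 is deactivated by ring size, by the neighbouring fully substituted carbon and by the inductive pull of the α-silyloxy group installed first.

Step 7
Reactants: 10 (3aR,7aR)-3a-[(TBS-oxy)methyl]-7a-(TMS-oxy)hexahydrospiro[indene-4,2'-[1,3]dioxolan]-1(2H)-one
Product: 11 (3aR,7aR)-3a-[(TBS-oxy)methyl]-1,7a-bis(TMS-oxy)-3,3a,5,6,7,7a-hexahydrospiro[indene-4,2'-[1,3]dioxolane] (C1=C2 silyl enol ether)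
Conditions: TMSCl (2.5 equiv), LiN(iPr)2 (1.3 equiv), THF, −78 °C
Reagents that add atoms: chlorotrimethylsilane, C[Si](C)(C)Cl
Why: With C4 ketalized, C2 is the only enolizable position, so kinetic deprotonation with in situ silylation should give a single silyl enol ether.

Step 8
Reactants: 11 (3aR,7aR)-3a-[(TBS-oxy)methyl]-1,7a-bis(TMS-oxy)-3,3a,5,6,7,7a-hexahydrospiro[indene-4,2'-[1,3]dioxolane]
Product: 13 (6R,7R)-6-[(TBS-oxy)methyl]-7-hydroxy-6-(2-oxoethyl)-1,4-dioxaspiro[4.5]decane-7-carboxylic acid, via silyl ester aldehyde 12 (not isolated)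
Conditions: O3, CH2Cl2, −78 °C; PPh3, −78 °C → rt; then AcOH/THF/H2O, rt
Reagents that add atoms: ozone, [O-][O+]=O
Why: Ozonolysis of the electron-rich silyl enol ether should cleave C1=C2 to the C1 silyl ester and the C2 aldehyde, and aqueous acetic acid then frees the acid and the tertiary alcohol while the primary silyl ether and the dioxolane stay.

Step 9
Reactants: 13 (6R,7R)-6-[(TBS-oxy)methyl]-7-hydroxy-6-(2-oxoethyl)-1,4-dioxaspiro[4.5]decane-7-carboxylic acid; 14 2,2-dimethyl-1,3-dioxane-4,6-dione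
Product: 16 (6R,7R)-6-[(TBS-oxy)methyl]-6-[2-(2,2-dimethyl-4,6-dioxo-1,3-dioxan-5-yl)ethyl]-7-hydroxy-1,4-dioxaspiro[4.5]decane-7-carboxylic acid, via alkylidene Meldrum's acid 15 (not isolated)
Conditions: Hantzsch ester, L-proline (20 mol %), EtOH, rt
Reagents that add atoms: none
Why: Proline-catalysed Knoevenagel condensation with in situ Hantzsch ester conjugate reduction (reductive alkylation of Meldrum's acid) should consume the aldehyde before the neighbouring primary alcohol is released, so no lactol can trap it.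

Step 10
Reactants: 16 (6R,7R)-6-[(TBS-oxy)methyl]-6-[2-(2,2-dimethyl-4,6-dioxo-1,3-dioxan-5-yl)ethyl]-7-hydroxy-1,4-dioxaspiro[4.5]decane-7-carboxylic acid
Product: 18 5-{2-[(3aR,7aR)-7a-hydroxy-1,4-dioxohexahydro-2-benzofuran-3a(1H)-yl]ethyl}-2,2-dimethyl-1,3-dioxane-4,6-dione, via hydroxy acid 17 (not isolated)
Conditions: 1 M HCl, THF, rt; then TsOH (5 mol %), toluene, 50 °C (azeotropic drying)
Reagents that add atoms: water, O
Why: Acid hydrolysis removes the silyl ether and the dioxolane, and acid-catalysed lactonization of the γ-hydroxy acid then joins the trans-disposed CH2OH and CO2H groups, giving the trans ring fusion already fixed in step 5.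

Step 11
Reactants: 18 5-{2-[(3aR,7aR)-7a-hydroxy-1,4-dioxohexahydro-2-benzofuran-3a(1H)-yl]ethyl}-2,2-dimethyl-1,3-dioxane-4,6-dione; 19 benzenethiol
Product: 20 2-{2-[(3aR,7aR)-7a-hydroxy-1,4-dioxohexahydro-2-benzofuran-3a(1H)-yl]ethyl}-3-oxo-3-(phenylsulfanyl)propanoic acid (both epimers at C2 of the acid)
Conditions: PhSH (3 equiv), toluene, 90 °C; used at once
Reagents that add atoms: none
Why: Thermal thiolysis of the Meldrum's acid ring (acyl substitution with loss of acetone) should give the malonic acid half thioester, the tertiary hydroxyl being held anti to the tether by the trans fusion and so unable to compete.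

Step 12
Reactants: 21 furan-3-carbaldehyde; 22 prop-1-ynylmagnesium bromide
Product: 23 1-(furan-3-yl)but-2-yn-1-ol (racemic)
Conditions: THF, 0 °C; aq. NH4Cl
Reagents that add atoms: none
Why: Grignard 1,2-addition of the alkynyl nucleophile to the aldehyde; the carbinol center is removed in step 13.

Step 13
Reactants: 23 1-(furan-3-yl)but-2-yn-1-ol
Product: 24 1-(furan-3-yl)but-2-yn-1-one
Conditions: MnO2, CH2Cl2, rt
Reagents that add atoms: none
Why: MnO2 oxidation of the doubly activated (propargylic, furylic) alcohol should give the ynone without touching the furan.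

Step 14
Reactants: 20 2-{2-[(3aR,7aR)-7a-hydroxy-1,4-dioxohexahydro-2-benzofuran-3a(1H)-yl]ethyl}-3-oxo-3-(phenylsulfanyl)propanoic acid; 24 1-(furan-3-yl)but-2-yn-1-one
Product: 26 (3aR,7aR)-3a-{2-[6-(furan-3-yl)-4-methyl-2-oxo-2H-pyran-3-yl]ethyl}-7a-hydroxyhexahydro-2-benzofuran-1,4-dione, via keto thioester 25 (not isolated)
Conditions: 24 (1.5 equiv), Et3N (1.2 equiv), THF, 0 °C → rt
Reagents that add atoms: none
Why: Triethylamine converts 20 into its ammonium carboxylate, whose thioester enol carbon adds in a 1,4-sense to the methyl-bearing alkyne carbon of 24 while CO2 is lost, so that pyrone C3–C4 is made and the allenolate is protonated to keto thioester 25. Enolization of 25 towards C5 gives the 2Z dienolate, whose oxygen attacks the thioester carbonyl and expels thiophenolate, so that O1–C2 is made and the aromatic 2-pyrone forms. The closest known reaction types are the amine-promoted decarboxylative Michael addition of malonic acid half thioesters and the Michael addition–lactonization of acyl-activated carbon acids with ynones to give 2-pyrones. The one ring that closes, the pyranone, does so by 6-exo-trig acyl substitution at the thioester; no stereocenter is created and both epimers of 20 converge. The step needs conjugate instead of carbonyl addition and Z geometry about C3=C4; the soft thioester enolate secures the first, and reversible allenolate–dienolate equilibration drained by the aromatizing lactonization secures the second. The base is too weak to enolize the cyclohexanone or open the lactone, the tertiary hydroxyl is anti to the tether, and the excess of 24 absorbs thiol that adds to it.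

Step 15
Reactants: 26 (3aR,7aR)-3a-{2-[6-(furan-3-yl)-4-methyl-2-oxo-2H-pyran-3-yl]ethyl}-7a-hydroxyhexahydro-2-benzofuran-1,4-dione
Product: 27 3a-{2-[6-(furan-3-yl)-4-methyl-2-oxo-2H-pyran-3-yl]ethyl}-4,7a-bis(TMS-oxy)-3a,6,7,7a-tetrahydro-2-benzofuran-1(3H)-one (formally 3aS,7aR; spatial arrangement as in 26)
Conditions: TMSOTf (2.5 equiv), Et3N (4 equiv), CH2Cl2, −78 → 0 °C
Reagents that add atoms: trimethylsilyl trifluoromethanesulfonate, C[Si](C)(C)OS(=O)(=O)C(F)(F)F
Why: Soft enolization should give the only possible enol ether of the ketone (C3a is quaternary, so only C5 carries α-hydrogens) and silylate the tertiary alcohol, under conditions too mild to harm the pyrone, lactone or furan.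

Step 16
Reactants: 27 3a-{2-[6-(furan-3-yl)-4-methyl-2-oxo-2H-pyran-3-yl]ethyl}-4,7a-bis(TMS-oxy)-3a,6,7,7a-tetrahydro-2-benzofuran-1(3H)-one
Product: 29 (3aR,7aR)-3a-{2-[6-(furan-3-yl)-4-methyl-2-oxo-2H-pyran-3-yl]ethyl}-7a-hydroxy-3a,7a-dihydro-2-benzofuran-1,4(3H,7H)-dione, via enone silyl ether 28 (not isolated)
Conditions: Pd(OAc)2 (1.1 equiv), MeCN, rt; then aq. citric acid, THF, rt
Reagents that add atoms: none
Why: In this Saegusa–Ito oxidation Pd(OAc)2 should palladate the silyl enol ether at C5 and β-hydride elimination gives the C5=C6 enone, after which mild acid removes the tertiary silyl ether; C3a and C7a are untouched.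

Compound list
1 | 2-(prop-2-en-1-yl)cyclohexane-1,3-dione | C=CCC1C(=O)CCCC1=O | starting material
2 | formaldehyde | C=O | starting material
3 | 2-(hydroxymethyl)-2-(prop-2-en-1-yl)cyclohexane-1,3-dione | C=CCC1(CO)C(=O)CCCC1=O | intermediate
4 | 2-[(TBS-oxy)methyl]-2-(prop-2-en-1-yl)cyclohexane-1,3-dione | C=CCC1(CO[Si](C)(C)C(C)(C)C)C(=O)CCCC1=O | intermediate
5 | 2-[3-(1,3,2-benzodioxaborol-2-yl)propyl]-2-[(TBS-oxy)methyl]cyclohexane-1,3-dione | O=C1CCCC(=O)C1(CCCB1Oc2ccccc2O1)CO[Si](C)(C)C(C)(C)C | intermediate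
6 | 2-[(TBS-oxy)methyl]-2-(3-hydroxypropyl)cyclohexane-1,3-dione | O=C1CCCC(=O)C1(CCCO)CO[Si](C)(C)C(C)(C)C | intermediate
7 | 3-{1-[(TBS-oxy)methyl]-2,6-dioxocyclohexyl}propanal | O=CCCC1(CO[Si](C)(C)C(C)(C)C)C(=O)CCCC1=O | intermediate
8 | (3aR,7aR)-3a-[(TBS-oxy)methyl]-7a-hydroxyhexahydro-1H-indene-1,4(2H)-dione | O=C1CC[C@]2(CO[Si](C)(C)C(C)(C)C)C(=O)CCC[C@]12O | intermediate
9 | (3aR,7aR)-3a-[(TBS-oxy)methyl]-7a-(TMS-oxy)hexahydro-1H-indene-1,4(2H)-dione | O=C1CC[C@]2(CO[Si](C)(C)C(C)(C)C)C(=O)CCC[C@]12O[Si](C)(C)C | intermediate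
10 | (3aR,7aR)-3a-[(TBS-oxy)methyl]-7a-(TMS-oxy)hexahydrospiro[indene-4,2'-[1,3]dioxolan]-1(2H)-one | O=C1CC[C@]2(CO[Si](C)(C)C(C)(C)C)C3(OCCO3)CCC[C@]12O[Si](C)(C)C | intermediate
11 | (3aR,7aR)-3a-[(TBS-oxy)methyl]-1,7a-bis(TMS-oxy)-3,3a,5,6,7,7a-hexahydrospiro[indene-4,2'-[1,3]dioxolane] | C[Si](C)(C)OC1=CC[C@]2(CO[Si](C)(C)C(C)(C)C)C3(OCCO3)CCC[C@]12O[Si](C)(C)C | intermediate
12 | trimethylsilyl (6R,7R)-6-[(TBS-oxy)methyl]-6-(2-oxoethyl)-7-(TMS-oxy)-1,4-dioxaspiro[4.5]decane-7-carboxylate | O=CC[C@@]2(CO[Si](C)(C)C(C)(C)C)[C@@](O[Si](C)(C)C)(C(=O)O[Si](C)(C)C)CCCC23OCCO3 | intermediate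
13 | (6R,7R)-6-[(TBS-oxy)methyl]-7-hydroxy-6-(2-oxoethyl)-1,4-dioxaspiro[4.5]decane-7-carboxylic acid | O=CC[C@@]2(CO[Si](C)(C)C(C)(C)C)[C@@](O)(C(O)=O)CCCC23OCCO3 | intermediate
14 | 2,2-dimethyl-1,3-dioxane-4,6-dione (Meldrum's acid) | CC1(C)OC(=O)CC(=O)O1 | starting material
15 | (6R,7R)-6-[(TBS-oxy)methyl]-6-[2-(2,2-dimethyl-4,6-dioxo-1,3-dioxan-5-ylidene)ethyl]-7-hydroxy-1,4-dioxaspiro[4.5]decane-7-carboxylic acid | CC1(C)OC(=O)C(=CC[C@@]2(CO[Si](C)(C)C(C)(C)C)[C@@](O)(C(O)=O)CCCC23OCCO3)C(=O)O1 | intermediate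
16 | (6R,7R)-6-[(TBS-oxy)methyl]-6-[2-(2,2-dimethyl-4,6-dioxo-1,3-dioxan-5-yl)ethyl]-7-hydroxy-1,4-dioxaspiro[4.5]decane-7-carboxylic acid | CC1(C)OC(=O)C(CC[C@@]2(CO[Si](C)(C)C(C)(C)C)[C@@](O)(C(O)=O)CCCC23OCCO3)C(=O)O1 | intermediate
17 | (1R,2R)-2-[2-(2,2-dimethyl-4,6-dioxo-1,3-dioxan-5-yl)ethyl]-1-hydroxy-2-(hydroxymethyl)-3-oxocyclohexane-1-carboxylic acid | CC1(C)OC(=O)C(CC[C@@]2(CO)[C@@](O)(C(O)=O)CCCC2=O)C(=O)O1 | intermediate
18 | 5-{2-[(3aR,7aR)-7a-hydroxy-1,4-dioxohexahydro-2-benzofuran-3a(1H)-yl]ethyl}-2,2-dimethyl-1,3-dioxane-4,6-dione | CC1(C)OC(=O)C(CC[C@@]23COC(=O)[C@@]2(O)CCCC3=O)C(=O)O1 | intermediate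
19 | benzenethiol | Sc1ccccc1 | starting material
20 | 2-{2-[(3aR,7aR)-7a-hydroxy-1,4-dioxohexahydro-2-benzofuran-3a(1H)-yl]ethyl}-3-oxo-3-(phenylsulfanyl)propanoic acid | OC(=O)C(CC[C@@]12COC(=O)[C@@]1(O)CCCC2=O)C(=O)Sc1ccccc1 | intermediate
21 | furan-3-carbaldehyde | O=Cc1ccoc1 | starting material
22 | prop-1-ynylmagnesium bromide | CC#C[Mg]Br | starting material
23 | 1-(furan-3-yl)but-2-yn-1-ol (racemic) | CC#CC(O)c1ccoc1 | intermediate
24 | 1-(furan-3-yl)but-2-yn-1-one | CC#CC(=O)c1ccoc1 | intermediate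
25 | S-phenyl 5-(furan-3-yl)-2-{2-[(3aR,7aR)-7a-hydroxy-1,4-dioxohexahydro-2-benzofuran-3a(1H)-yl]ethyl}-3-methyl-5-oxopent-3-enethioate (alkene isomers, both C2 epimers) | CC(=CC(=O)c1ccoc1)C(CC[C@@]12COC(=O)[C@@]1(O)CCCC2=O)C(=O)Sc1ccccc1 | intermediate
26 | (3aR,7aR)-3a-{2-[6-(furan-3-yl)-4-methyl-2-oxo-2H-pyran-3-yl]ethyl}-7a-hydroxyhexahydro-2-benzofuran-1,4-dione | Cc1cc(-c2ccoc2)oc(=O)c1CC[C@@]12COC(=O)[C@@]1(O)CCCC2=O | intermediate
27 | 3a-{2-[6-(furan-3-yl)-4-methyl-2-oxo-2H-pyran-3-yl]ethyl}-4,7a-bis(TMS-oxy)-3a,6,7,7a-tetrahydro-2-benzofuran-1(3H)-one (formally 3aS,7aR) | Cc1cc(-c2ccoc2)oc(=O)c1CC[C@@]12COC(=O)[C@@]1(O[Si](C)(C)C)CCC=C2O[Si](C)(C)C | intermediate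
28 | (3aR,7aR)-3a-{2-[6-(furan-3-yl)-4-methyl-2-oxo-2H-pyran-3-yl]ethyl}-7a-(TMS-oxy)-3a,7a-dihydro-2-benzofuran-1,4(3H,7H)-dione | Cc1cc(-c2ccoc2)oc(=O)c1CC[C@@]12COC(=O)[C@@]1(O[Si](C)(C)C)CC=CC2=O | intermediate
29 | (3aR,7aR)-3a-{2-[6-(furan-3-yl)-4-methyl-2-oxo-2H-pyran-3-yl]ethyl}-7a-hydroxy-3a,7a-dihydro-2-benzofuran-1,4(3H,7H)-dione | Cc1cc(-c2ccoc2)oc(=O)c1CC[C@@]12COC(=O)[C@@]1(O)CC=CC2=O | target

Total step count: 16. Longest linear sequence: 14 steps (steps 1–11 and 14–16); steps 12–13 make the ynone separately.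

Steps most likely to fail

Step 14. The thioester enolate may be protonated after loss of CO2 before it has added to the ynone (plain decarboxylation), or the ynone may be consumed by liberated thiolate. The fallback sets out from 18. Its Meldrum's acid C–H should add under Et3N catalysis to 24 to give the alkenyl Meldrum's acid F1, so that the C3–C4 bond exists before any CO2 is lost. Heating F1 with PhSH and a little Et3N in toluene should then open the dioxanedione, release acetone and CO2 and close the pyrone, which comes back to the route at 26.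

Step 5. The chiral carbene may discriminate poorly between the two enantiotopic carbonyl groups, or the cyclization may stall next to the bulky silyloxymethyl group. The fallback sets out from 7 and uses the small achiral carbene from 3-benzyl-5-(2-hydroxyethyl)-4-methylthiazolium chloride and Et3N; the cis ring fusion is still enforced. This should give 8 together with its mirror image, the ent-acyloin F2, and separation on a chiral stationary phase comes back to the route at 8.

Step 6. Chemoselectivity between the two ketones may be lost, with ketalization at both or at neither. The fallback sets out from 4 and installs the dioxolane while the two carbonyls are still equivalent, giving the racemic mono-ketal F3. Hydroboration (catechol boronate F4, not isolated) and oxidation give alcohol F5, and Dess–Martin oxidation gives aldehyde F6. The achiral thiazolium carbene then closes the acyloin ring onto the only ketone left, giving hydroxy ketal F7 together with its enantiomer F8, which are separated on a chiral stationary phase. F7, under the conditions of step 7 with a second equivalent of base, comes back to the route at 11. This costs half the material.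

Further compounds
F1 | step 14 | 5-[4-(furan-3-yl)-4-oxobut-2-en-2-yl]-5-{2-[(3aR,7aR)-7a-hydroxy-1,4-dioxohexahydro-2-benzofuran-3a(1H)-yl]ethyl}-2,2-dimethyl-1,3-dioxane-4,6-dione | CC(=CC(=O)c1ccoc1)C1(CC[C@@]23COC(=O)[C@@]2(O)CCCC3=O)C(=O)OC(C)(C)OC1=O
F2 | step 5 | (3aS,7aS)-3a-[(TBS-oxy)methyl]-7a-hydroxyhexahydro-1H-indene-1,4(2H)-dione | O=C1CC[C@@]2(CO[Si](C)(C)C(C)(C)C)C(=O)CCC[C@@]12O
F3 | step 6 | 6-[(TBS-oxy)methyl]-6-(prop-2-en-1-yl)-1,4-dioxaspiro[4.5]decan-7-one (racemic) | C=CCC1(CO[Si](C)(C)C(C)(C)C)C(=O)CCCC12OCCO2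
F4 | step 6 | 6-[3-(1,3,2-benzodioxaborol-2-yl)propyl]-6-[(TBS-oxy)methyl]-1,4-dioxaspiro[4.5]decan-7-one (racemic) | O=C1CCCC2(OCCO2)C1(CCCB1Oc2ccccc2O1)CO[Si](C)(C)C(C)(C)C
F5 | step 6 | 6-[(TBS-oxy)methyl]-6-(3-hydroxypropyl)-1,4-dioxaspiro[4.5]decan-7-one (racemic) | O=C1CCCC2(OCCO2)C1(CCCO)CO[Si](C)(C)C(C)(C)C
F6 | step 6 | 3-{6-[(TBS-oxy)methyl]-7-oxo-1,4-dioxaspiro[4.5]decan-6-yl}propanal (racemic) | O=CCCC1(CO[Si](C)(C)C(C)(C)C)C(=O)CCCC12OCCO2
F7 | step 6 | (3aR,7aR)-3a-[(TBS-oxy)methyl]-7a-hydroxyhexahydrospiro[indene-4,2'-[1,3]dioxolan]-1(2H)-one | O=C1CC[C@]2(CO[Si](C)(C)C(C)(C)C)C3(OCCO3)CCC[C@]12O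
F8 | step 6 | (3aS,7aS)-3a-[(TBS-oxy)methyl]-7a-hydroxyhexahydrospiro[indene-4,2'-[1,3]dioxolan]-1(2H)-one | O=C1CC[C@@]2(CO[Si](C)(C)C(C)(C)C)C3(OCCO3)CCC[C@@]12O
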